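The route rests on one feature of the dioxane ring (O1; C2 carrying syringyl ring B; C3 carrying C9H2OH; O4; ring A with C4a on O4, C5-OMe, C7-propenal, C8a on O1). C2 and the hydroxyl oxygen on C9 are 1,3-related through C3, so they can be the carbon and the oxygen of a single ArCHO group once C2–C3 and O–C9 are tied into an oxetane.
Bilagrewin ⇒ C7 aldehyde (Wittig, two-carbon ylide) ⇒ C7 nitrile (iBu2AlH). The nitrile is the C7 placeholder because it reaches the aldehyde without an oxidant, which the free syringyl phenol would not tolerate.
(2S,3S)-nitrile ⇒ racemic trans-benzodioxane, resolved as its bis-(1S)-camphanate, because two achiral photopartners cannot give a facial bias at C3.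
trans-Benzodioxane ⇒ 2-aryl-3-(2-hydroxyaryloxy)oxetane (acid: C2–O cleaved, O1–C2 closed, C9–OH released) ⇒ C8a bromide (borylation, oxidation) ⇒ MOM-syringaldehyde + ring A aryl vinyl ether (Paternò–Büchi: C2–C3 and O–C9).
Ring order: rings A and B are bought; the oxetane is closed first (step 3) and is then traded for the dioxane ring (step 6).

Key step: step 3

Remark on the chemistry: the target is the (2S,3S), 2,3-trans isomer. Compounds 6 to 10 are racemic and are drawn as the antipode with C3 as in the target. Compounds 6 to 9 are mixtures of C2 epimers, drawn as the 2,3-trans isomer, and both epimers are carried on.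

Step 1
Reactants: 1 syringaldehyde (4-hydroxy-3,5-dimethoxybenzaldehyde)
Product: 2 3,5-dimethoxy-4-(methoxymethoxy)benzaldehyde
Conditions: MOMCl, iPr2NEt, CH2Cl2, 0 °C to rt
Reagents that add atoms: chloromethyl methyl ether (MOMCl), COCCl
Why: Williamson-type O-alkylation of the phenoxide with the reactive α-chloro ether should give the MOM acetal, which masks the easily oxidised phenol during irradiation and palladium chemistry and is removed by the acid of step 6.

Step 2
Reactants: 3 3-bromo-4-hydroxy-5-methoxybenzonitrile; 4 vinyl acetate
Product: 5 3-bromo-5-methoxy-4-(vinyloxy)benzonitrile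
Conditions: [Ir(cod)Cl]2 (cat.), Na2CO3, vinyl acetate (excess), toluene, 100 °C; filtration through basic alumina
Reagents that add atoms: vinyl acetate 4, CC(=O)OC=C
Why: Iridium-catalysed transfer vinylation (addition of the phenol to iridium-bound vinyl acetate, then β-acetoxy elimination) is an established one-step way from phenols to aryl vinyl ethers and leaves C–Br and C≡N untouched.

Step 3
Reactants: 2 3,5-dimethoxy-4-(methoxymethoxy)benzaldehyde; 5 3-bromo-5-methoxy-4-(vinyloxy)benzonitrile
Product: 6 (±)-3-bromo-4-({(2R,3S)-2-[3,5-dimethoxy-4-(methoxymethoxy)phenyl]oxetan-3-yl}oxy)-5-methoxybenzonitrile (2,3-trans drawn; the 2,3-cis epimer is kept in the mixture)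
Conditions: hν (350 nm lamps, borosilicate filter), 5 (3 equiv), K2CO3 (solid), degassed benzene (0.1 M in 2), 15 °C; Et3N-washed silica gel, excess 5 recovered
Reagents that add atoms: none
Why: Paternò–Büchi reaction: only aldehyde 2 absorbs at 350 nm and crosses to its triplet (in this trialkoxy series the lowest triplet is largely π,π* and reacts through the nearby n,π* state, hence slowly, which is why 5 is used in excess and concentrated), and its electrophilic oxygen bonds to the terminal CH2 (future C9) of 5 to give a triplet 1,4-biradical with spin on benzylic C2 and on the aryloxy-bearing C3. Spin inversion followed by C2–C3 radical recombination closes the oxetane, so the one new ring arises by collapse of a 1,4-biradical (overall a stepwise [2+2] cycloaddition with no thermal counterpart), and the closest known cases are the additions of aromatic aldehydes to alkyl vinyl ethers and silyl enol ethers, which give 3-oxy-substituted oxetanes. The selectivity the step needs is regiochemical, 3-aryloxy- over 2-aryloxyoxetane, and the substrate secures it because O-attack at CH2 leaves an oxygen-stabilised secondary radical whereas attack at the inner carbon would leave a primary one; the acetal-type minor regioisomer is removed by chromatography. C3 is created without facial bias, since neither partner nor the medium is chiral, so 6 is racemic and its absolute configuration is settled by the resolution in step 7. C2 is set by the conformation of the biradical at the moment of spin inversion, only a weak cis/trans preference is expected, and none is needed because both epimers converge in step 6. Chemoselectivity rests on wavelength and triplet energies: the bromo(cyano)aryl vinyl ether neither absorbs at 350 nm nor accepts energy from the lower-lying aldehyde triplet, so the C–Br bond should persist, and solid K2CO3 scavenges traces of acid that would open 6 or hydrolyse 5.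

Step 4
Reactants: 6 (±)-oxetane bromide
Product: 7 (±)-4-({(2R,3S)-2-[3,5-dimethoxy-4-(methoxymethoxy)phenyl]oxetan-3-yl}oxy)-3-methoxy-5-(4,4,5,5-tetramethyl-1,3,2-dioxaborolan-2-yl)benzonitrile
Conditions: B2pin2, Pd(dppf)Cl2 (cat.), KOAc, 1,4-dioxane, 85 °C
Reagents that add atoms: bis(pinacolato)diboron, CC1(C)OB(OC1(C)C)B2OC(C)(C)C(C)(C)O2
Why: Miyaura borylation (oxidative addition of zerovalent palladium into C8a–Br, acetate-assisted transmetalation, reductive elimination) runs under weakly basic conditions that leave oxetane, MOM acetal, nitrile, C2 and C3 alone.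

Step 5
Reactants: 7 (±)-oxetane pinacol boronate
Product: 8 (±)-4-({(2R,3S)-2-[3,5-dimethoxy-4-(methoxymethoxy)phenyl]oxetan-3-yl}oxy)-3-hydroxy-5-methoxybenzonitrile
Conditions: 30% aq H2O2, NaHCO3, THF–H2O, 0 °C to rt; extractive work-up, used without delay
Reagents that add atoms: hydrogen peroxide, OO
Why: Oxidative ipso-hydroxylation of the aryl boronate (1,2-shift of the aryl group from boron to peroxide oxygen, then hydrolysis) places O1 on C8a, and the hydrogencarbonate buffer is too mild for nitrile hydration or for phenoxide attack on the unactivated oxetane.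

Step 6
Reactants: 8 (±)-oxetane phenol
Product: 10 (±)-trans-2-(4-hydroxy-3,5-dimethoxyphenyl)-3-(hydroxymethyl)-5-methoxy-2,3-dihydro-1,4-benzodioxine-7-carbonitrile, via MOM-protected benzodioxane 9 (not isolated)
Conditions: 2 M aq HCl–1,4-dioxane (1:4), 0.02 M, 45 °C
Reagents that add atoms: none
Why: Acid-catalysed intramolecular oxetane opening (6-exo-tet, SN1-like): protonation of the strained ether ionises C2–O rather than C9–O because only C2 is benzylic to electron-rich ring B, O1 captures the cation to close the dioxane ring while the former carbonyl oxygen is released as the C9 hydroxyl, C3 is not touched, and after hydrolysis of the MOM group the free para-phenol makes the O1–C2 bond reversible so that both C2 epimers should drain into the diequatorial 2,3-trans isomer.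

Step 7
Reactants: 10 (±)-trans-benzodioxane nitrile; 11 (1S)-(−)-camphanic chloride
Product: 12 (2S,3S)-bis[(1S,4R)-camphanate] of 10 (esters at the ring B phenol and at C9–OH)
Conditions: 11 (2.4 equiv), Et3N, DMAP (cat.), CH2Cl2, 0 °C to rt; diastereomers separated on silica gel, then recrystallised
Reagents that add atoms: (1S)-(−)-camphanic chloride 11, ClC(=O)[C@@]12CC[C@@](C)(C(=O)O1)C2(C)C
Why: DMAP-catalysed acylation of both hydroxyls with an enantiopure acid chloride that has no α-hydrogen turns the enantiomers of 10 into two diastereomers that differ right next to C3 and should be separable (classical resolution), and the known camphanoyl configuration lets the (2S,3S) isomer be identified by X-ray analysis.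

Step 8
Reactants: 12 (2S,3S)-bis-camphanate
Product: 13 (2S,3S)-2-(4-hydroxy-3,5-dimethoxyphenyl)-3-(hydroxymethyl)-5-methoxy-2,3-dihydro-1,4-benzodioxine-7-carbonitrile
Conditions: K2CO3, MeOH–THF, 0 °C to rt; then aq NH4Cl
Reagents that add atoms: none
Why: Base-catalysed transesterification (methanolysis) frees the phenol and the primary alcohol without breaking a bond at C3, and any reversible opening at C2 through the phenoxide can only return the more stable trans isomer.

Step 9
Reactants: 13 (2S,3S)-benzodioxane nitrile
Product: 15 (2S,3S)-2-(4-hydroxy-3,5-dimethoxyphenyl)-3-(hydroxymethyl)-5-methoxy-2,3-dihydro-1,4-benzodioxine-7-carbaldehyde, via aldimine 14 (not isolated)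
Conditions: iBu2AlH (5 equiv), CH2Cl2, −78 to −20 °C; then 1 M aq HCl, 0 °C
Reagents that add atoms: water, O
Why: Partial reduction of a nitrile with iBu2AlH: once both O–H groups are taken up as aluminium alkoxides, one hydride adds to C≡N to give an aluminium-bound aldimine that resists further reduction and is hydrolysed to the aldehyde on work-up, so no oxidant meets the syringyl phenol.

Step 10
Reactants: 15 (2S,3S)-benzodioxane carbaldehyde; 16 (triphenylphosphoranylidene)acetaldehyde
Product: 17 bilagrewin
Conditions: 16 (1.2 equiv), toluene–THF (4:1), 80 °C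
Reagents that add atoms: (triphenylphosphoranylidene)acetaldehyde 16, O=CC=P(c1ccccc1)(c1ccccc1)c1ccccc1
Why: Wittig olefination with the stabilised formylmethylene ylide, which is too weakly basic to deprotonate the phenol or disturb C2 and C3, should give the E-enal as stabilised ylides do, and keeping the ylide near one equivalent curbs a second homologation.

Compound list
1 | syringaldehyde | COc1cc(C=O)cc(OC)c1O | starting material
2 | 3,5-dimethoxy-4-(methoxymethoxy)benzaldehyde | COCOc1c(OC)cc(C=O)cc1OC | intermediate
3 | 3-bromo-4-hydroxy-5-methoxybenzonitrile | N#Cc1cc(Br)c(O)c(OC)c1 | starting material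
4 | vinyl acetate | CC(=O)OC=C | starting material
5 | 3-bromo-5-methoxy-4-(vinyloxy)benzonitrile | N#Cc1cc(Br)c(OC=C)c(OC)c1 | intermediate
6 | (±)-2-aryl-3-aryloxyoxetane bromide, (2R,3S)-trans antipode drawn, cis epimer present | COCOc1c(OC)cc(cc1OC)[C@H]2OC[C@@H]2Oc3c(Br)cc(cc3OC)C#N | intermediate
7 | (±)-oxetane pinacol boronate, drawn as for 6 | COCOc1c(OC)cc(cc1OC)[C@H]2OC[C@@H]2Oc3c(B4OC(C)(C)C(C)(C)O4)cc(cc3OC)C#N | intermediate
8 | (±)-oxetane with free O1 phenol, drawn as for 6 | COCOc1c(OC)cc(cc1OC)[C@H]2OC[C@@H]2Oc3c(O)cc(cc3OC)C#N | intermediate
9 | (±)-MOM-protected benzodioxane nitrile, trans drawn, not isolated | COCOc1c(OC)cc(cc1OC)[C@@H]2Oc3cc(C#N)cc(OC)c3O[C@H]2CO | intermediate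
10 | (±)-trans-benzodioxane nitrile with free phenol and C9–OH, (2S,3S) antipode drawn | COc1cc(cc(OC)c1O)[C@@H]2Oc3cc(C#N)cc(OC)c3O[C@H]2CO | intermediate
11 | (1S)-(−)-camphanic chloride, (1S,4R) | ClC(=O)[C@@]12CC[C@@](C)(C(=O)O1)C2(C)C | starting material
12 | (2S,3S)-bis[(1S,4R)-camphanate] | COc1cc(cc(OC)c1OC(=O)[C@@]45CC[C@@](C)(C(=O)O4)C5(C)C)[C@@H]2Oc3cc(C#N)cc(OC)c3O[C@H]2COC(=O)[C@@]67CC[C@@](C)(C(=O)O6)C7(C)C | intermediate
13 | (2S,3S)-benzodioxane nitrile, single enantiomer | COc1cc(cc(OC)c1O)[C@@H]2Oc3cc(C#N)cc(OC)c3O[C@H]2CO | intermediate
14 | (2S,3S)-aldimine, aluminium-bound in the flask, drawn in its free N–H and O–H form, not isolated | COc1cc(cc(OC)c1O)[C@@H]2Oc3cc(C=N)cc(OC)c3O[C@H]2CO | intermediate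
15 | (2S,3S)-benzodioxane-7-carbaldehyde | COc1cc(cc(OC)c1O)[C@@H]2Oc3cc(C=O)cc(OC)c3O[C@H]2CO | intermediate
16 | (triphenylphosphoranylidene)acetaldehyde | O=CC=P(c1ccccc1)(c1ccccc1)c1ccccc1 | starting material
17 | bilagrewin, (2S,3S), E-enal | COc1cc([C@@H]2Oc3cc(/C=C/C=O)cc(OC)c3O[C@H]2CO)cc(OC)c1O | target

Total step count: 10. Longest linear sequence: 9 steps (3 → 5 → 6 → 7 → 8 → 10 → 12 → 13 → 15 → 17; the branch from 1 is equally long).

Steps most likely to fail

Step 3. The donor-rich, largely π,π* triplet may add too slowly to an only moderately electron-rich alkene. Hydrogen abstraction, pinacol-type coupling, erosion of regioselectivity or photolytic loss of bromine could then take over.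
- The fallback makes the same oxetane by ionic chemistry. It sets out from 3 (with 2 as partner) and comes back at 6.
- O-alkylation of 3 with ethyl bromoacetate (K2CO3, acetone, reflux) gives ethyl (2-bromo-4-cyano-6-methoxyphenoxy)acetate F1.
- The lithium enolate of F1 (LiN(iPr)2, THF, −78 °C) adds to aldehyde 2 to give the β-hydroxy-α-aryloxy ester F2.
- LiBH4 in THF reduces only the ester, giving the 1,3-diol F3.
- TsCl in pyridine at 0 °C sulfonylates the primary hydroxyl, giving the monotosylate F4.
- NaH in THF closes the ring by 4-exo-tet Williamson displacement to racemic 6 as a C2 epimer mixture, which is all that step 4 requires.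

Step 7. The acylation itself is safe. The risk is too small a difference in mobility and solubility between the two bis-camphanates, so that the separation fails.
- The fallback drops covalent diastereomers. It separates the enantiomers of 10 directly by preparative supercritical-fluid chromatography on an immobilised amylose tris(3,5-dimethylphenylcarbamate) phase (CO2–MeOH).
- It sets out from 10 and comes back at 13, so steps 7 and 8 fall away.
- The configuration is assigned by converting a sample into 12 for X-ray analysis.
- No compound outside the list is made (F0).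

Step 6. The opened cation may fragment with loss of the C9 carbon, be trapped by water or chloride, or oligomerise. The cis-to-trans drift in acid may also stay incomplete.
- The fallback takes the cascade apart and moves the C2 correction from the acid to the base manifold. It sets out from 8 and comes back at 10.
- Catalytic camphorsulfonic acid in dry CH2Cl2 at −20 °C isomerises 8 to 9, which is now isolated. This is a water-free, kinetically controlled intramolecular oxetane opening by a phenol.
- HCl in MeOH at rt then removes the MOM group from the already closed ring.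
- K2CO3 in DMF at 50 °C equilibrates C2 through reversible phenoxide-driven opening and reclosure of O1–C2 (para-quinone methide pathway), giving the trans isomer.
- No compound outside the list is made (F0).

Further compounds
F1 | step 3 | ethyl (2-bromo-4-cyano-6-methoxyphenoxy)acetate | CCOC(=O)COc1c(Br)cc(cc1OC)C#N
F2 | step 3 | (±)-ethyl 2-(2-bromo-4-cyano-6-methoxyphenoxy)-3-[3,5-dimethoxy-4-(methoxymethoxy)phenyl]-3-hydroxypropanoate, both diastereomers, the one leading to trans-6 drawn | COCOc1c(OC)cc(cc1OC)[C@@H](O)[C@H](C(=O)OCC)Oc2c(Br)cc(cc2OC)C#N
F3 | step 3 | (±)-3-bromo-4-({1-[3,5-dimethoxy-4-(methoxymethoxy)phenyl]-1,3-dihydroxypropan-2-yl}oxy)-5-methoxybenzonitrile, drawn as for F2 | COCOc1c(OC)cc(cc1OC)[C@@H](O)[C@H](CO)Oc2c(Br)cc(cc2OC)C#N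
F4 | step 3 | (±)-primary p-toluenesulfonate of F3, drawn as for F2 | COCOc1c(OC)cc(cc1OC)[C@@H](O)[C@H](COS(=O)(=O)c3ccc(C)cc3)Oc2c(Br)cc(cc2OC)C#N
F0 | step 7 | none | none
F0 | step 6 | none | none
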